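**Retrosynthetic overview**
- C–Br last: anti-selective α′-bromination of the (S)-4-hydroxycyclopentenone, which gives the trans bromohydrin.
- The only ring (the cyclopentenone) comes from an intramolecular aldol condensation of an open-chain (10S)-10-hydroxy-9,12-diketone on the C18 chain (C13 onto C9).
- Key C11–C12 bond: the acyl anion equivalent (Breslow intermediate) of (Z)-hept-4-enal adds to the β-carbon of a 2-silyloxy vinyl ketone, joining two normally electrophilic carbons; catalyst-controlled protonation sets C10.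
- The 2-silyloxy enone comes from kinetic enol silylation of a 1,2-diketone, itself made from the monomethyl azelate acid chloride and a 1-ethoxyvinyl stannane (masked acetyl anion).

Assumption: the (S)-triazolium salt is taken to give the 10S adduct in step 3 (untested for this acceptor; the (R)-salt is used if the sense is reversed), and methyl 9-chloro-9-oxononanoate is bought as such.

Step 1
Reactants: 1 methyl 9-chloro-9-oxononanoate; 2 tributyl(1-ethoxyvinyl)stannane
Product: 4 methyl 9,10-dioxoundecanoate, via ethoxy enone 3 (not isolated)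
Conditions: PdCl2(PPh3)2 (2 mol %), toluene, 80 °C; then 1 M HCl, THF, rt
Reagents that add atoms: water, O
Why: Stille acylation of the aliphatic acid chloride with the 1-ethoxyvinyl stannane gives the 2-ethoxy enone, whose enol ether is hydrolysed by dilute acid to the 1,2-diketone without touching the methyl ester; no stereocenter is formed.

Step 2
Reactants: 4 methyl 9,10-dioxoundecanoate
Product: 5 methyl 10-[(tert-butyldimethylsilyl)oxy]-9-oxoundec-10-enoate
Conditions: LiN(SiMe3)2 (1.05 equiv), THF, −78 °C; TBSOTf (1.1 equiv), −78 to −40 °C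
Reagents that add atoms: tert-butyldimethylsilyl trifluoromethanesulfonate, CC(C)(C)[Si](C)(C)OS(=O)(=O)C(F)(F)F
Why: Kinetic deprotonation of the unhindered methyl group followed by O-silylation (silyl enol ether formation) gives the terminal 2-silyloxy enone, and any internal regioisomer is a β-substituted enone that stays inert in step 3 and is removed there; no stereocenter is formed.

Step 3
Reactants: 5 methyl 10-[(tert-butyldimethylsilyl)oxy]-9-oxoundec-10-enoate; 6 (Z)-hept-4-enal
Product: 7 methyl (10S,15Z)-10-[(tert-butyldimethylsilyl)oxy]-9,12-dioxooctadec-15-enoate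
Conditions: (S)-5-benzyl-2-(2,4,6-trimethylphenyl)-6,8-dihydro-5H-[1,2,4]triazolo[3,4-c][1,4]oxazin-2-ium chloride (10 mol %), KOC(CH3)3 (8 mol %), toluene, 0 °C to rt, 24 h
Reagents that add atoms: none
Why: Proposed new method: a Stetter reaction in which the carbene-derived Breslow intermediate of 6 adds to the unsubstituted β-carbon of the captodative 2-silyloxy enone 5 and the resulting enol is protonated at C10 by proton transfer inside the chiral catalyst pocket before the catalyst leaves, which sets 10S, the closest known reactions being Stetter additions of (Z)-hept-4-enal to vinyl ketones and the enantioselective Stetter/protonation of 2-acetamidoacrylates and 2-alkyl acrylates with this catalyst class, while the bulky silyl ether slows re-enolisation of the new centre.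

Step 4
Reactants: 7 methyl (10S,15Z)-10-[(tert-butyldimethylsilyl)oxy]-9,12-dioxooctadec-15-enoate
Product: 9 methyl 8-[(5S)-5-hydroxy-3-oxo-2-[(2Z)-pent-2-en-1-yl]cyclopent-1-en-1-yl]octanoate, via hydroxy diketone 8 (not isolated)
Conditions: HF·pyridine, THF, 0 °C to rt; NaHCO3 wash; then K2CO3 (0.5 equiv), MeOH, 0 °C, 2 h
Reagents that add atoms: none
Why: Desilylation followed by base-mediated intramolecular aldol condensation (the rethrolone closure of 3-hydroxy-2,5-diones), in which the C13 enolate of the unactivated ketone attacks the hydroxyl-activated C9 ketone and E1cB loss of water gives the tetrasubstituted enone, while the carbinol centre takes no part in bond formation and the methanolic carbonate spares the methyl ester.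

Step 5
Reactants: 9 methyl 8-[(5S)-5-hydroxy-3-oxo-2-[(2Z)-pent-2-en-1-yl]cyclopent-1-en-1-yl]octanoate
Product: 12 methyl 8-[(4S,5R)-4-bromo-5-hydroxy-3-oxo-2-[(2Z)-pent-2-en-1-yl]cyclopent-1-en-1-yl]octanoate, via bis-silyl dienol ether 10 (not isolated), via bromo silyl ether 11 (not isolated)
Conditions: LiN(SiMe3)2 (2.2 equiv), THF, −78 °C; Me3SiCl (2.4 equiv), −78 to −40 °C; N-bromosuccinimide (1.05 equiv), −78 °C; then 1 M HCl, THF, 0 °C
Reagents that add atoms: N-bromosuccinimide, O=C1CCC(=O)N1Br
Why: Kinetic α′-deprotonation of the alkoxide (whose β-oxido group cannot be eliminated), double silylation and electrophilic bromination of the silyl enol ether put bromine anti to the neighbouring silyloxy group, giving the trans (4S,5R) bromohydrin after mild acidic loss of the transient trimethylsilyl ether, the silyl enol ether being far more reactive toward N-bromosuccinimide than the isolated Z-alkene.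

**Compound list**
1 | methyl 9-chloro-9-oxononanoate | COC(=O)CCCCCCCC(Cl)=O | starting material
2 | tributyl(1-ethoxyvinyl)stannane | CCCC[Sn](CCCC)(CCCC)C(=C)OCC | starting material
3 | methyl 10-ethoxy-9-oxoundec-10-enoate | C=C(OCC)C(=O)CCCCCCCC(=O)OC | intermediate
4 | methyl 9,10-dioxoundecanoate | CC(=O)C(=O)CCCCCCCC(=O)OC | intermediate
5 | methyl 10-[(tert-butyldimethylsilyl)oxy]-9-oxoundec-10-enoate | C=C(O[Si](C)(C)C(C)(C)C)C(=O)CCCCCCCC(=O)OC | intermediate
6 | (Z)-hept-4-enal | CC/C=C\CCC=O | starting material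
7 | methyl (10S,15Z)-10-[(tert-butyldimethylsilyl)oxy]-9,12-dioxooctadec-15-enoate | CC/C=C\CCC(=O)C[C@H](O[Si](C)(C)C(C)(C)C)C(=O)CCCCCCCC(=O)OC | intermediate
8 | methyl (10S,15Z)-10-hydroxy-9,12-dioxooctadec-15-enoate | CC/C=C\CCC(=O)C[C@H](O)C(=O)CCCCCCCC(=O)OC | intermediate
9 | methyl 8-[(5S)-5-hydroxy-3-oxo-2-[(2Z)-pent-2-en-1-yl]cyclopent-1-en-1-yl]octanoate | CC/C=C\CC1=C(CCCCCCCC(=O)OC)[C@@H](O)CC1=O | intermediate
10 | methyl 8-[(5S)-2-[(2Z)-pent-2-en-1-yl]-3,5-bis[(trimethylsilyl)oxy]cyclopenta-1,3-dien-1-yl]octanoate | CC/C=C\CC1=C(CCCCCCCC(=O)OC)[C@@H](O[Si](C)(C)C)C=C1O[Si](C)(C)C | intermediate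
11 | methyl 8-[(4S,5R)-4-bromo-3-oxo-2-[(2Z)-pent-2-en-1-yl]-5-[(trimethylsilyl)oxy]cyclopent-1-en-1-yl]octanoate | CC/C=C\CC1=C(CCCCCCCC(=O)OC)[C@@H](O[Si](C)(C)C)[C@H](Br)C1=O | intermediate
12 | methyl 8-[(4S,5R)-4-bromo-5-hydroxy-3-oxo-2-[(2Z)-pent-2-en-1-yl]cyclopent-1-en-1-yl]octanoate | CC/C=C\CC1=C(CCCCCCCC(=O)OC)[C@@H](O)[C@H](Br)C1=O | target

**Step count and risks**
Total step count: 5. Longest linear sequence: 5 steps (1 → 4 → 5 → 7 → 9 → 12).

The three steps most likely to fail:

Step 3. The 2-silyloxy enone is an untested, less electrophilic Stetter acceptor, and both the level and the sense of the protonation selectivity are unknown. The fallback gives up catalyst control and resolves instead. It sets out from 5 and 6. An achiral Stetter reaction with 3-benzyl-5-(2-hydroxyethyl)-4-methylthiazolium chloride and triethylamine in dioxane at 70 °C (the most reactive carbene class for aliphatic aldehydes) gives racemic methyl (15Z)-10-[(tert-butyldimethylsilyl)oxy]-9,12-dioxooctadec-15-enoate F1. HF·pyridine then K2CO3 in methanol takes it through racemic methyl (15Z)-10-hydroxy-9,12-dioxooctadec-15-enoate F2 to racemic methyl 8-[5-hydroxy-3-oxo-2-[(2Z)-pent-2-en-1-yl]cyclopent-1-en-1-yl]octanoate F3. Kinetic resolution with Burkholderia cepacia lipase (Amano PS) and vinyl acetate in tert-butyl methyl ether at 30 °C, run to about 55 % conversion, acetylates the (R)-enantiomer to methyl 8-[(5R)-5-acetoxy-3-oxo-2-[(2Z)-pent-2-en-1-yl]cyclopent-1-en-1-yl]octanoate F4, as is known for rethrolone alcohols. The unreacted (S)-alcohol is separated, and the route comes back at 9.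

Step 4. The free α-hydroxy ketone 8 may lose enantiopurity through its enediol, may eliminate water to the enedione, or may close through the C8 enolate under carbonate. The fallback closes the ring before the hydroxyl is unmasked and uses enamine activation in place of an enolate. It sets out from 7. Pyrrolidine and acetic acid (0.3 equiv each) in toluene at 40 °C form the enamine only at the unhindered C12 ketone, and aldol condensation onto C9 gives methyl 8-[(5S)-5-[(tert-butyldimethylsilyl)oxy]-3-oxo-2-[(2Z)-pent-2-en-1-yl]cyclopent-1-en-1-yl]octanoate F5. HF·pyridine in THF then removes the silyl group, and the route comes back at 9.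

Step 5. The one-pot dianion sequence may suffer γ-deprotonation, closure of the bromo alkoxide to the epoxide, or incomplete transient protection. The fallback uses an isolable protecting group and purifies the protected bromide before a mild unmasking. It sets out from 9. Et3SiCl and imidazole in DMF give methyl 8-[(5S)-3-oxo-2-[(2Z)-pent-2-en-1-yl]-5-[(triethylsilyl)oxy]cyclopent-1-en-1-yl]octanoate F6. LiN(SiMe3)2 and Me3SiCl at −78 °C give methyl 8-[(5S)-2-[(2Z)-pent-2-en-1-yl]-5-[(triethylsilyl)oxy]-3-[(trimethylsilyl)oxy]cyclopenta-1,3-dien-1-yl]octanoate F7, which is not isolated. N-bromosuccinimide at −78 °C gives methyl 8-[(4S,5R)-4-bromo-3-oxo-2-[(2Z)-pent-2-en-1-yl]-5-[(triethylsilyl)oxy]cyclopent-1-en-1-yl]octanoate F8, which is purified. Acetic acid/THF/water at rt removes the triethylsilyl ether, and the route comes back at 12.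

Further compounds
F1 | step 3 | racemic methyl (15Z)-10-[(tert-butyldimethylsilyl)oxy]-9,12-dioxooctadec-15-enoate | CC/C=C\CCC(=O)CC(O[Si](C)(C)C(C)(C)C)C(=O)CCCCCCCC(=O)OC
F2 | step 3 | racemic methyl (15Z)-10-hydroxy-9,12-dioxooctadec-15-enoate | CC/C=C\CCC(=O)CC(O)C(=O)CCCCCCCC(=O)OC
F3 | step 3 | racemic methyl 8-[5-hydroxy-3-oxo-2-[(2Z)-pent-2-en-1-yl]cyclopent-1-en-1-yl]octanoate | CC/C=C\CC1=C(CCCCCCCC(=O)OC)C(O)CC1=O
F4 | step 3 | methyl 8-[(5R)-5-acetoxy-3-oxo-2-[(2Z)-pent-2-en-1-yl]cyclopent-1-en-1-yl]octanoate | CC/C=C\CC1=C(CCCCCCCC(=O)OC)[C@H](OC(C)=O)CC1=O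
F5 | step 4 | methyl 8-[(5S)-5-[(tert-butyldimethylsilyl)oxy]-3-oxo-2-[(2Z)-pent-2-en-1-yl]cyclopent-1-en-1-yl]octanoate | CC/C=C\CC1=C(CCCCCCCC(=O)OC)[C@@H](O[Si](C)(C)C(C)(C)C)CC1=O
F6 | step 5 | methyl 8-[(5S)-3-oxo-2-[(2Z)-pent-2-en-1-yl]-5-[(triethylsilyl)oxy]cyclopent-1-en-1-yl]octanoate | CC/C=C\CC1=C(CCCCCCCC(=O)OC)[C@@H](O[Si](CC)(CC)CC)CC1=O
F7 | step 5 | methyl 8-[(5S)-2-[(2Z)-pent-2-en-1-yl]-5-[(triethylsilyl)oxy]-3-[(trimethylsilyl)oxy]cyclopenta-1,3-dien-1-yl]octanoate | CC/C=C\CC1=C(CCCCCCCC(=O)OC)[C@@H](O[Si](CC)(CC)CC)C=C1O[Si](C)(C)C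
F8 | step 5 | methyl 8-[(4S,5R)-4-bromo-3-oxo-2-[(2Z)-pent-2-en-1-yl]-5-[(triethylsilyl)oxy]cyclopent-1-en-1-yl]octanoate | CC/C=C\CC1=C(CCCCCCCC(=O)OC)[C@@H](O[Si](CC)(CC)CC)[C@H](Br)C1=O
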